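**Plan**

- Retrosynthesis: the benzyl ester and the two methyl ethers next to the carbonyl groups are unmasked last. Ring B is then cut at C1–C6 and C2–C3, with CO2 put back between C6 and C3, giving a 4-aroyloxy-6-pentyl-2-pyrone and benzyl 3-methoxypropiolate.
- Enabling feature: C3 to C6 of ring B (H, acyloxy, H, pentyl) are C3 to C6 of an O-acylated 4-hydroxy-6-pentyl-2-pyrone, and C1 (carboxyl) and C2 (oxygen) are the two carbons of a push-pull alkoxypropiolate.
- Further cuts: the depside C(=O)–O bond (pyrone hydroxyl plus ring A acid chloride), the pentyl chain of the pyrone at its C1–C2 bond, and the ring A carboxyl carbon and chlorine from olivetol dimethyl ether.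
- Forward order: ring A acid (C2 chlorination by ortho-lithiation, formylation, oxidation); pentylpyrone; depside ester made on the pyrone; ring B closed by cycloaddition and CO2 loss; ether cleavage and hydrogenolysis.
- Stereochemistry: the target has no stereocentre. Only the orientation of the cycloaddition matters, and it is set by the matched polarisation of pyrone and alkyne.

Key step: step 8

Remark on the chemistry: the dienophile carries a methyl ynol ether, because an O-ethyl alkynyl ether would lose ethylene by a retro-ene reaction at the cycloaddition temperature. The ring A phenol travels as its methyl ether and is freed by the same BCl3 treatment as the ring B ether.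

**Route**

Step 1
Reactants: 1 olivetol dimethyl ether (1,3-dimethoxy-5-pentylbenzene)
Product: 3 2-chloro-1,3-dimethoxy-5-pentylbenzene, via aryllithium 2 (not isolated)
Conditions: n-BuLi (1.1 equiv), THF, 0 °C to rt; then C2Cl6, −78 °C to rt
Reagents that add atoms: hexachloroethane, ClC(Cl)(Cl)C(Cl)(Cl)Cl
Why: Directed ortho-metalation places lithium on the carbon between the two methoxy groups, and chlorine transfer from hexachloroethane to this aryllithium fixes the halogen between the two oxygens without regiochemical ambiguity.

Step 2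
Reactants: 3 2-chloro-1,3-dimethoxy-5-pentylbenzene
Product: 4 3-chloro-2,4-dimethoxy-6-pentylbenzaldehyde
Conditions: Cl2CHOMe, TiCl4, CH2Cl2, −78 to 0 °C; then ice and aqueous HCl
Reagents that add atoms: dichloromethyl methyl ether, COC(Cl)Cl
Why: Rieche formylation is an electrophilic aromatic substitution, and the two free ring positions of the symmetrical arene are equivalent and each ortho and para to a methoxy group, so a single aldehyde should form.

Step 3
Reactants: 4 3-chloro-2,4-dimethoxy-6-pentylbenzaldehyde
Product: 5 3-chloro-2,4-dimethoxy-6-pentylbenzoic acid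
Conditions: NaClO2, NaH2PO4, 2-methyl-2-butene, t-BuOH/H2O, rt
Reagents that add atoms: sodium chlorite, [Na+].[O-]Cl=O
Why: Pinnick oxidation converts the hindered electron-rich aldehyde into the acid under buffered conditions, while the alkene traps hypochlorous acid before it can chlorinate the ring.

Step 4
Reactants: 6 4-hydroxy-6-methyl-2H-pyran-2-one
Product: 8 4-hydroxy-6-pentyl-2H-pyran-2-one, via dilithio dianion 7 (not isolated)
Conditions: LiN(i-Pr)2 (commercial solution, 2.2 equiv), THF/DMPU, −78 °C; n-BuI, −78 to 0 °C; aqueous HCl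
Reagents that add atoms: 1-iodobutane, CCCCI
Why: In this dianion alkylation the second equivalent of amide base removes a proton from the vinylogous 6-methyl group of the lithium pyronate, and the resulting carbanion, the more reactive site, is butylated by the primary iodide.

Step 5
Reactants: 5 3-chloro-2,4-dimethoxy-6-pentylbenzoic acid
Product: 9 3-chloro-2,4-dimethoxy-6-pentylbenzoyl chloride
Conditions: (COCl)2, DMF (catalytic), CH2Cl2, 0 °C to rt; evaporate and use crude
Reagents that add atoms: oxalyl chloride, O=C(Cl)C(=O)Cl
Why: Acid chloride formation by DMF-catalysed reaction with oxalyl chloride activates the doubly ortho-substituted acid, whose methyl ethers tolerate the HCl set free.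

Step 6
Reactants: 8 4-hydroxy-6-pentyl-2H-pyran-2-one; 9 3-chloro-2,4-dimethoxy-6-pentylbenzoyl chloride
Product: 10 2-oxo-6-pentyl-2H-pyran-4-yl 3-chloro-2,4-dimethoxy-6-pentylbenzoate
Conditions: Et3N, CH2Cl2, 0 °C to rt (no DMAP)
Reagents that add atoms: none
Why: O-Acylation of the acidic pyrone hydroxyl by the acyl chloride with triethylamine gives the 4-acyloxy-2-pyrone, and leaving out a nucleophilic catalyst avoids the Fries-type shift of the acyl group to C3.

Step 7
Reactants: 11 trichloroethylene
Product: 14 benzyl 3-methoxyprop-2-ynoate, via (E)-1,2-dichloro-1-methoxyethene 12 (not isolated), via lithium methoxyacetylide 13 (not isolated)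
Conditions: KOMe (1.0 equiv), THF, −50 °C to rt; n-BuLi (2.1 equiv), −78 to −40 °C; ClCO2Bn, −78 to 0 °C; pH 7 buffer
Reagents that add atoms: potassium methoxide, C[O-].[K+]; benzyl chloroformate, O=C(Cl)OCc1ccccc1
Why: In this ynol ether synthesis from trichloroethylene, methoxide replaces a vinylic chlorine by elimination–addition, n-BuLi then effects dehydrochlorination and chlorine–lithium exchange to the lithium alkoxyacetylide, and C-acylation by the chloroformate gives the push-pull alkyne.

Step 8
Reactants: 10 2-oxo-6-pentyl-2H-pyran-4-yl 3-chloro-2,4-dimethoxy-6-pentylbenzoate; 14 benzyl 3-methoxyprop-2-ynoate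
Product: 16 benzyl 4-[(3-chloro-2,4-dimethoxy-6-pentylbenzoyl)oxy]-2-methoxy-6-pentylbenzoate, via bridged bicyclic lactone 15 (not isolated)
Conditions: 14 (3 equiv), 1,2-dichlorobenzene, BHT (catalytic), sealed tube, 160 °C
Reagents that add atoms: none
Why: The pyrone diene C3=C4–C5=C6 and the alkyne should combine in a thermal (4+2) cycloaddition to the 2-oxabicyclo[2.2.2]octadienone 15, which loses CO2 by cycloreversion at the same temperature. The closest known reaction type is the Diels–Alder and CO2-extrusion benzannulation of 2-pyrones with alkynes. Ring B is closed by this intermolecular cycloaddition, which forms C2–C3 and C1–C6, and it aromatises on CO2 loss without an oxidant. No stereocentre remains, since the two bridgehead centres of 15 disappear with the CO2. The selectivity needed is regiochemical: pyrone C3 (alpha to the lactone carbonyl and beta to the acyloxy oxygen) is the nucleophilic terminus and C6 the electrophilic one, while the methoxy-bearing alkyne carbon is electrophilic and the ester-bearing carbon nucleophilic, so the matched pairing puts methoxy next to C3–H and the ester next to pentyl. The methyl ynol ether has no beta hydrogen, so no retro-ene path to a ketene competes, and the excess of alkyne offsets its oligomerisation.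

Step 9
Reactants: 16 benzyl 4-[(3-chloro-2,4-dimethoxy-6-pentylbenzoyl)oxy]-2-methoxy-6-pentylbenzoate
Product: 17 benzyl 4-[(3-chloro-2-hydroxy-4-methoxy-6-pentylbenzoyl)oxy]-2-hydroxy-6-pentylbenzoate
Conditions: BCl3 (4 equiv), CH2Cl2, −78 to 0 °C; then H2O
Reagents that add atoms: none
Why: In this chelation-controlled ether cleavage BCl3 binds each ester carbonyl together with its ortho methoxy oxygen and chloride removes the methyl group, whereas the ring A methoxy group para to the carbonyl lacks this assistance and both esters should survive at low temperature.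

Step 10
Reactants: 17 benzyl 4-[(3-chloro-2-hydroxy-4-methoxy-6-pentylbenzoyl)oxy]-2-hydroxy-6-pentylbenzoate
Product: 18 4-[(3-chloro-2-hydroxy-4-methoxy-6-pentylbenzoyl)oxy]-2-hydroxy-6-pentylbenzoic acid
Conditions: H2 (1 atm), Pd/C (10 wt% palladium on carbon), EtOAc, rt, short reaction time
Reagents that add atoms: none
Why: Hydrogenolysis of the benzyl ester frees the acid under neutral conditions that spare the depside ester, and a short contact time in ethyl acetate should keep the aryl chloride intact.

**Compound list**

1 | olivetol dimethyl ether (1,3-dimethoxy-5-pentylbenzene) | CCCCCc1cc(OC)cc(OC)c1 | starting material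
2 | 2-lithio-1,3-dimethoxy-5-pentylbenzene (aryllithium, not isolated) | CCCCCc1cc(OC)c([Li])c(OC)c1 | intermediate
3 | 2-chloro-1,3-dimethoxy-5-pentylbenzene | CCCCCc1cc(OC)c(Cl)c(OC)c1 | intermediate
4 | 3-chloro-2,4-dimethoxy-6-pentylbenzaldehyde | CCCCCc1cc(OC)c(Cl)c(OC)c1C=O | intermediate
5 | 3-chloro-2,4-dimethoxy-6-pentylbenzoic acid | CCCCCc1cc(OC)c(Cl)c(OC)c1C(=O)O | intermediate
6 | 4-hydroxy-6-methyl-2H-pyran-2-one | Cc1cc(O)cc(=O)o1 | starting material
7 | dilithio dianion of 6, lithiated at the 4-oxygen and at the 6-methyl carbon (not isolated) | [Li]Cc1cc(O[Li])cc(=O)o1 | intermediate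
8 | 4-hydroxy-6-pentyl-2H-pyran-2-one | CCCCCc1cc(O)cc(=O)o1 | intermediate
9 | 3-chloro-2,4-dimethoxy-6-pentylbenzoyl chloride | CCCCCc1cc(OC)c(Cl)c(OC)c1C(Cl)=O | intermediate
10 | 2-oxo-6-pentyl-2H-pyran-4-yl 3-chloro-2,4-dimethoxy-6-pentylbenzoate | CCCCCc1cc(OC(=O)c2c(CCCCC)cc(OC)c(Cl)c2OC)cc(=O)o1 | intermediate
11 | trichloroethylene | ClC=C(Cl)Cl | starting material
12 | (E)-1,2-dichloro-1-methoxyethene (not isolated) | CO/C(Cl)=C\Cl | intermediate
13 | lithium methoxyacetylide (not isolated) | COC#C[Li] | intermediate
14 | benzyl 3-methoxyprop-2-ynoate | COC#CC(=O)OCc1ccccc1 | intermediate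
15 | benzyl 5-[(3-chloro-2,4-dimethoxy-6-pentylbenzoyl)oxy]-8-methoxy-3-oxo-1-pentyl-2-oxabicyclo[2.2.2]octa-5,7-diene-7-carboxylate (racemic bridged lactone, not isolated) | O=C1OC2(CCCCC)C=C(OC(=O)c3c(CCCCC)cc(OC)c(Cl)c3OC)C1C(OC)=C2C(=O)OCc1ccccc1 | intermediate
16 | benzyl 4-[(3-chloro-2,4-dimethoxy-6-pentylbenzoyl)oxy]-2-methoxy-6-pentylbenzoate | CCCCCc1cc(OC(=O)c2c(CCCCC)cc(OC)c(Cl)c2OC)cc(OC)c1C(=O)OCc1ccccc1 | intermediate
17 | benzyl 4-[(3-chloro-2-hydroxy-4-methoxy-6-pentylbenzoyl)oxy]-2-hydroxy-6-pentylbenzoate | CCCCCc1cc(OC(=O)c2c(CCCCC)cc(OC)c(Cl)c2O)cc(O)c1C(=O)OCc1ccccc1 | intermediate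
18 | 4-[(3-chloro-2-hydroxy-4-methoxy-6-pentylbenzoyl)oxy]-2-hydroxy-6-pentylbenzoic acid | CCCCCc1cc(OC(=O)c2c(CCCCC)cc(OC)c(Cl)c2O)cc(O)c1C(=O)O | target

**Count and risks**

Total step count: 10. Longest linear sequence: 8 steps (steps 1, 2, 3, 5, 6, 8, 9, 10).

Steps most likely to fail:

1. Step 8. The push-pull alkyne may oligomerise or hydrate faster than it adds to the weakly polarised and sterically loaded pyrone, or the partners may combine with the opposite orientation. The fallback sets out from 5 and returns at 17; it gives up the cycloaddition and joins two preformed rings. BCl3 in CH2Cl2 cleaves the methyl ether next to the carboxyl group of 5 to give 3-chloro-2-hydroxy-4-methoxy-6-pentylbenzoic acid F1. Purchased olivetolic acid (2,4-dihydroxy-6-pentylbenzoic acid, CCCCCc1cc(O)cc(O)c1C(=O)O) is benzylated with BnBr and KHCO3 in DMF to benzyl 2,4-dihydroxy-6-pentylbenzoate F2. F1 and F2 are condensed with trifluoroacetic anhydride in toluene at rt, where the non-chelated C4 hydroxyl of F2 should be acylated, giving 17, and step 10 follows.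

2. Step 7. The acetylide may add a second time to the ester just formed, or the sensitive ynol ether may be hydrated during isolation. The fallback sets out from 13 and returns at 14. The acetylide 13 is quenched with dry CO2 at −78 °C to lithium 3-methoxyprop-2-ynoate F3, a carboxylate that cannot be attacked again. After exchange of the solvent for DMF, O-alkylation with benzyl bromide should give 14.

3. Step 9. The Lewis acid may over-react: loss of the benzyl group with benzylation of an electron-rich ring, cleavage of the para methoxy group of ring A, or acyl–oxygen fission of the depside once boron sits on its carbonyl. The fallback sets out from 8 and 5 and returns at 17; it moves both ether cleavages ahead of the depside bond. Pyrone 8 is acetylated (Ac2O, pyridine) to 2-oxo-6-pentyl-2H-pyran-4-yl acetate F4. Heating F4 with 14 as in step 8 should give, through the bridged lactone F5, benzyl 4-acetoxy-2-methoxy-6-pentylbenzoate F6. BCl3 removes the methyl group next to the benzyl ester to give benzyl 4-acetoxy-2-hydroxy-6-pentylbenzoate F7. K2CO3 in MeOH at 0 °C removes the acetate to give benzyl 2,4-dihydroxy-6-pentylbenzoate F2, which is condensed with acid F1 (from 5 and BCl3, as in the first fallback) using trifluoroacetic anhydride to give 17.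

**Further compounds**

F1 | step 8 | 3-chloro-2-hydroxy-4-methoxy-6-pentylbenzoic acid | CCCCCc1cc(OC)c(Cl)c(O)c1C(=O)O
F2 | step 8 | benzyl 2,4-dihydroxy-6-pentylbenzoate | CCCCCc1cc(O)cc(O)c1C(=O)OCc1ccccc1
F3 | step 7 | lithium 3-methoxyprop-2-ynoate | COC#CC(=O)[O-].[Li+]
F4 | step 9 | 2-oxo-6-pentyl-2H-pyran-4-yl acetate | CCCCCc1cc(OC(C)=O)cc(=O)o1
F5 | step 9 | benzyl 5-acetoxy-8-methoxy-3-oxo-1-pentyl-2-oxabicyclo[2.2.2]octa-5,7-diene-7-carboxylate (racemic, not isolated) | O=C1OC2(CCCCC)C=C(OC(C)=O)C1C(OC)=C2C(=O)OCc1ccccc1
F6 | step 9 | benzyl 4-acetoxy-2-methoxy-6-pentylbenzoate | CCCCCc1cc(OC(C)=O)cc(OC)c1C(=O)OCc1ccccc1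
F7 | step 9 | benzyl 4-acetoxy-2-hydroxy-6-pentylbenzoate | CCCCCc1cc(OC(C)=O)cc(O)c1C(=O)OCc1ccccc1
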